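The target is cut at the lactone C4–O bond. The γ-lactone (C1–C2–C3–C4–O) fused to the 1,2-dioxane (C3–C4–C5–C6–O–O) has at C4 a methyl and the lactone oxygen beside the C3 acetic arm, which is what remains when a carboxyl adds across an exocyclic C4=CH2. Iodine-triggered lactone closure therefore builds the second ring, the C4–O bond and the quaternary C4 stereocentre in one operation, with C3 dictating the cis fusion. Its substrate is a (3R,6S)-4-methylidene-1,2-dioxane-3-acetic acid carrying a silyloxymethyl group at C6, made from (S)-2-methylglycidol by alkyne carbometalation, singlet-oxygen ene reaction and invertive epoxide opening; the 10-phenyldecyl chain is added last.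

Key step: step 11

Assumption: (S)-2-methylglycidol of high enantiomeric purity and (9-bromononyl)benzene are taken as purchasable; atom labels C1–C6 are those of the lactone and dioxane defined above.

Step 1
Reactants: 1 (S)-2-methylglycidol
Product: 2 (2R)-2-{[(4-methoxyphenyl)methoxy]methyl}-2-methyloxirane
Conditions: NaH, 4-methoxybenzyl chloride, Bu4NI (cat.), THF/DMF, 0 °C to rt
Reagents that add atoms: 4-methoxybenzyl chloride, COc1ccc(CCl)cc1
Why: Williamson etherification of the primary alkoxide leaves the quaternary centre untouched (a Payne shift of this alkoxide is degenerate and returns the same enantiomer), and the R descriptor of 2 reflects only the changed substituent priorities.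

Step 2
Reactants: 2 (2R)-2-{[(4-methoxyphenyl)methoxy]methyl}-2-methyloxirane
Product: 3 (2R)-1-[(4-methoxyphenyl)methoxy]-2-methylpent-4-yn-2-ol
Conditions: LiC≡CH·H2NCH2CH2NH2, DMSO, 0 °C to rt; then H2O
Reagents that add atoms: lithium acetylide–ethylenediamine complex, [Li+].[C-]#C.NCCN
Why: SN2 opening of the epoxide by the acetylide occurs at the unsubstituted ring carbon, so the C–O bond of the tertiary centre that becomes C6 is not touched.

Step 3
Reactants: 3 (2R)-1-[(4-methoxyphenyl)methoxy]-2-methylpent-4-yn-2-ol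
Product: 5 (2R,4E)-5-iodo-1-[(4-methoxyphenyl)methoxy]-2,4-dimethylpent-4-en-2-ol, via alkenylalane 4 (not isolated)
Conditions: Me3Al, Cp2ZrCl2, CH2Cl2, 0 °C to rt; then I2, THF, −30 to 0 °C
Reagents that add atoms: trimethylaluminium, C[Al](C)C; iodine, [I][I]
Why: Zirconium-catalysed carboalumination (Negishi) adds methyl and aluminium syn across the terminal alkyne with methyl on the internal carbon, and iodinolysis of the C–Al bond with retention gives the E alkenyl iodide that fixes the later C3=C4 geometry.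

Step 4
Reactants: 5 (2R,4E)-5-iodo-1-[(4-methoxyphenyl)methoxy]-2,4-dimethylpent-4-en-2-ol
Product: 6 methyl (3E,6R)-6-hydroxy-7-[(4-methoxyphenyl)methoxy]-4,6-dimethylhept-3-enoate
Conditions: BrZnCH2CO2Me (from BrCH2CO2Me and Zn in THF), Pd(PPh3)4 (cat.), THF/DMPU, 50 °C
Reagents that add atoms: methyl bromoacetate (used as its zinc reagent), COC(=O)CBr
Why: Negishi cross-coupling of the alkenyl iodide with the Reformatsky zinc enolate proceeds with retention of the alkene geometry and installs the CH2CO2Me arm as a β,γ-unsaturated ester without a base strong enough to move the double bond.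

Step 5
Reactants: 6 methyl (3E,6R)-6-hydroxy-7-[(4-methoxyphenyl)methoxy]-4,6-dimethylhept-3-enoate
Product: 7 methyl (3E,6R)-6,7-dihydroxy-4,6-dimethylhept-3-enoate
Conditions: DDQ, CH2Cl2/pH 7 buffer, 0 °C to rt
Reagents that add atoms: none
Why: Oxidative cleavage of the 4-methoxybenzyl ether by DDQ (hydride abstraction and hydrolysis of the resulting oxocarbenium ion) is selective for the electron-rich benzyl ether over the trisubstituted alkene, the ester and the tertiary alcohol.

Step 6
Reactants: 7 methyl (3E,6R)-6,7-dihydroxy-4,6-dimethylhept-3-enoate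
Product: 9 methyl (3E)-4-methyl-5-[(2R)-2-methyloxiran-2-yl]pent-3-enoate, via primary tosylate 8 (not isolated)
Conditions: TsCl, Et3N, Bu2SnO (cat.), CH2Cl2, 0 °C; then K2CO3, MeOH, 0 °C
Reagents that add atoms: none
Why: Tin-assisted selective tosylation of the primary hydroxyl and intramolecular Williamson displacement by the tertiary alkoxide close the 2,2-disubstituted epoxide with retention at the quaternary carbon, whose C–O bond is never broken.

Step 7
Reactants: 9 methyl (3E)-4-methyl-5-[(2R)-2-methyloxiran-2-yl]pent-3-enoate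
Product: 10 methyl (3RS)-3-hydroperoxy-4-methylidene-5-[(2R)-2-methyloxiran-2-yl]pentanoate (both C3 epimers)
Conditions: O2, tetraphenylporphyrin (cat.), visible light, CH2Cl2, 0 °C
Reagents that add atoms: dioxygen, O=O
Why: Schenck ene reaction of singlet oxygen places the hydroperoxide on C3 and moves the double bond to C4=CH2, since hydrogen is taken from the methyl on the more substituted side of the E alkene (cis effect) while the C2 hydrogens are deactivated by the ester and the C5 hydrogens lie on the unreactive side beside a quaternary carbon, and because nothing controls the face of attack both C3 epimers are expected.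

Step 8
Reactants: 10 methyl (3RS)-3-hydroperoxy-4-methylidene-5-[(2R)-2-methyloxiran-2-yl]pentanoate
Product: 11 methyl 2-[(3R,6S)-6-(hydroxymethyl)-6-methyl-4-methylidene-1,2-dioxan-3-yl]acetate
Conditions: Amberlyst-15 (cat.), CH2Cl2, 0 °C to rt; then chromatography to remove the unwanted C3 epimer
Reagents that add atoms: none
Why: Acid-catalysed intramolecular epoxide opening by the hydroperoxide in the 6-exo-tet mode at the tertiary carbon proceeds with inversion and so sets C6 as S, frees the primary alcohol, and gives two dioxanes epimeric at C3 that are diastereomers and separable on silica gel.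

Step 9
Reactants: 11 methyl 2-[(3R,6S)-6-(hydroxymethyl)-6-methyl-4-methylidene-1,2-dioxan-3-yl]acetate
Product: 12 methyl 2-[(3R,6S)-6-({[tert-butyl(dimethyl)silyl]oxy}methyl)-6-methyl-4-methylidene-1,2-dioxan-3-yl]acetate
Conditions: TBSCl, imidazole, DMF, 0 °C to rt
Reagents that add atoms: tert-butyl(chloro)dimethylsilane, CC(C)(C)[Si](C)(C)Cl
Why: Silylation of the primary alcohol with TBSCl and imidazole caps the only other internal nucleophile before the halolactonisation.

Step 10
Reactants: 12 methyl 2-[(3R,6S)-6-({[tert-butyl(dimethyl)silyl]oxy}methyl)-6-methyl-4-methylidene-1,2-dioxan-3-yl]acetate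
Product: 13 2-[(3R,6S)-6-({[tert-butyl(dimethyl)silyl]oxy}methyl)-6-methyl-4-methylidene-1,2-dioxan-3-yl]acetic acid
Conditions: LiOH·H2O, THF/H2O, 0 °C; then 0.5 M HCl to pH 4, 0 °C
Reagents that add atoms: lithium hydroxide, [Li+].[OH-]
Why: Saponification of the methyl ester with lithium hydroxide at 0 °C is expected to be faster than β-elimination of the peroxide oxygen, and the dialkyl peroxide and the silyl ether tolerate cold aqueous base and a brief mild acidification.

Step 11
Reactants: 13 2-[(3R,6S)-6-({[tert-butyl(dimethyl)silyl]oxy}methyl)-6-methyl-4-methylidene-1,2-dioxan-3-yl]acetic acid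
Product: 14 (3S,4aR,7aR)-3-({[tert-butyl(dimethyl)silyl]oxy}methyl)-4a-(iodomethyl)-3-methyl-3,4,4a,7a-tetrahydrofuro[3,2-c][1,2]dioxin-6(7H)-one
Conditions: I2, NaHCO3, MeCN, 0 °C, dark
Reagents that add atoms: iodine, [I][I]
Why: Molecular iodine adds reversibly to the 1,1-disubstituted C4=CH2 bond and the iodonium ion is captured at its more substituted end, C4, by the carboxylate tethered at C3, so that the C4–O bond, the γ-lactone and a CH2I group arise together. The closest known reaction type is the iodolactonisation of γ,δ-unsaturated carboxylic acids to iodomethyl γ-lactones. The lactone ring closes in the 5-exo-trig mode. The new stereocentre C4 is controlled by the existing C3 centre, because the one-carbon tether delivers the carboxylate by axial attack to the face of C4 that is syn to the arm in the chair with the arm equatorial, which gives the cis ring fusion and R at C4, the trans-fused γ-lactone being strained. The step needs 5-exo (Markovnikov) over 6-endo closure, which the tertiary C4 and the ring size secure, and it needs chemoselectivity for the alkene over the O–O bond and the C6 oxygen, which the non-reducing bicarbonate-buffered medium and the silyl ether secure.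

Step 12
Reactants: 14 (3S,4aR,7aR)-3-({[tert-butyl(dimethyl)silyl]oxy}methyl)-4a-(iodomethyl)-3-methyl-3,4,4a,7a-tetrahydrofuro[3,2-c][1,2]dioxin-6(7H)-one
Product: 15 (3S,4aR,7aR)-3-({[tert-butyl(dimethyl)silyl]oxy}methyl)-3,4a-dimethyl-3,4,4a,7a-tetrahydrofuro[3,2-c][1,2]dioxin-6(7H)-one
Conditions: Bu3SnH, Et3B (cat.), air, toluene, 0 °C to rt
Reagents that add atoms: none
Why: Radical chain deiodination with tributyltin hydride gives a primary radical that is γ to the nearer peroxide oxygen and geometrically unable to attack the O–O bond, so it is simply reduced to the C4 methyl group without change at C4.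

Step 13
Reactants: 15 (3S,4aR,7aR)-3-({[tert-butyl(dimethyl)silyl]oxy}methyl)-3,4a-dimethyl-3,4,4a,7a-tetrahydrofuro[3,2-c][1,2]dioxin-6(7H)-one
Product: 16 (3S,4aR,7aR)-3-(hydroxymethyl)-3,4a-dimethyl-3,4,4a,7a-tetrahydrofuro[3,2-c][1,2]dioxin-6(7H)-one
Conditions: HF·pyridine, pyridine/THF, 0 °C to rt
Reagents that add atoms: none
Why: Fluoride-mediated desilylation with pyridine-buffered HF frees the primary alcohol under non-basic conditions, which protects the β-peroxy lactone from elimination.

Step 14
Reactants: 16 (3S,4aR,7aR)-3-(hydroxymethyl)-3,4a-dimethyl-3,4,4a,7a-tetrahydrofuro[3,2-c][1,2]dioxin-6(7H)-one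
Product: 17 (3S,4aR,7aR)-3,4a-dimethyl-6-oxo-3,4,4a,6,7,7a-hexahydrofuro[3,2-c][1,2]dioxine-3-carbaldehyde
Conditions: Dess–Martin periodinane, NaHCO3, CH2Cl2, 0 °C to rt
Reagents that add atoms: none
Why: Dess–Martin oxidation gives the aldehyde under buffered neutral conditions, and the quaternary α-carbon excludes enolisation and base-induced peroxide fragmentation at C6.

Step 15
Reactants: 18 (9-bromononyl)benzene
Product: 19 triphenyl(9-phenylnonyl)phosphonium bromide
Conditions: PPh3, MeCN, reflux
Reagents that add atoms: triphenylphosphine, c1ccc(cc1)P(c1ccccc1)c1ccccc1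
Why: SN2 quaternisation of triphenylphosphine by the primary bromide gives the phosphonium salt.

Step 16
Reactants: 17 (3S,4aR,7aR)-3,4a-dimethyl-6-oxo-3,4,4a,6,7,7a-hexahydrofuro[3,2-c][1,2]dioxine-3-carbaldehyde; 19 triphenyl(9-phenylnonyl)phosphonium bromide
Product: 21 (3S,4aR,7aR)-3,4a-dimethyl-3-[(1Z)-10-phenyldec-1-en-1-yl]-3,4,4a,7a-tetrahydrofuro[3,2-c][1,2]dioxin-6(7H)-one, via phosphonium ylide 20 (not isolated)
Conditions: 19, NaN(SiMe3)2, THF, −78 to 0 °C; then 17, −78 to −20 °C
Reagents that add atoms: none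
Why: Wittig olefination with the salt-free non-stabilised ylide attacks the non-enolisable aldehyde at low temperature faster than it deprotonates the lactone, and the Z/E outcome is irrelevant because the alkene is saturated in the next step.

Step 17
Reactants: 21 (3S,4aR,7aR)-3,4a-dimethyl-3-[(1Z)-10-phenyldec-1-en-1-yl]-3,4,4a,7a-tetrahydrofuro[3,2-c][1,2]dioxin-6(7H)-one
Product: 22 (3R,4aR,7aR)-3,4a-dimethyl-3-(10-phenyldecyl)-3,4,4a,7a-tetrahydrofuro[3,2-c][1,2]dioxin-6(7H)-one
Conditions: KO2CN=NCO2K, AcOH, CH2Cl2/MeOH, 0 °C to rt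
Reagents that add atoms: none
Why: Diimide reduction transfers two hydrogens in a concerted syn fashion to the disubstituted alkene and, unlike catalytic hydrogenation, does not cleave the O–O bond or touch the lactone.

Compound list
1 | (S)-2-methylglycidol, [(2S)-2-methyloxiran-2-yl]methanol | C[C@]1(CO)CO1 | starting material
2 | (2R)-2-{[(4-methoxyphenyl)methoxy]methyl}-2-methyloxirane | C[C@]1(COCc2ccc(OC)cc2)CO1 | intermediate
3 | (2R)-1-[(4-methoxyphenyl)methoxy]-2-methylpent-4-yn-2-ol | C[C@](O)(COCc1ccc(OC)cc1)CC#C | intermediate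
4 | [(1E,4R)-4-[(dimethylalumanyl)oxy]-5-[(4-methoxyphenyl)methoxy]-2,4-dimethylpent-1-en-1-yl](dimethyl)alumane, formed in the flask | C[C@](O[Al](C)C)(COCc1ccc(OC)cc1)C/C(C)=C/[Al](C)C | intermediate
5 | (2R,4E)-5-iodo-1-[(4-methoxyphenyl)methoxy]-2,4-dimethylpent-4-en-2-ol | C[C@](O)(COCc1ccc(OC)cc1)C/C(C)=C/I | intermediate
6 | methyl (3E,6R)-6-hydroxy-7-[(4-methoxyphenyl)methoxy]-4,6-dimethylhept-3-enoate | COC(=O)C/C=C(\C)C[C@@](C)(O)COCc1ccc(OC)cc1 | intermediate
7 | methyl (3E,6R)-6,7-dihydroxy-4,6-dimethylhept-3-enoate | COC(=O)C/C=C(\C)C[C@@](C)(O)CO | intermediate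
8 | methyl (3E,6R)-6-hydroxy-4,6-dimethyl-7-{[(4-methylphenyl)sulfonyl]oxy}hept-3-enoate, formed in the flask | COC(=O)C/C=C(\C)C[C@@](C)(O)COS(=O)(=O)c1ccc(C)cc1 | intermediate
9 | methyl (3E)-4-methyl-5-[(2R)-2-methyloxiran-2-yl]pent-3-enoate | COC(=O)C/C=C(\C)C[C@]1(C)CO1 | intermediate
10 | methyl (3RS)-3-hydroperoxy-4-methylidene-5-[(2R)-2-methyloxiran-2-yl]pentanoate, both C3 epimers | COC(=O)CC(OO)C(=C)C[C@]1(C)CO1 | intermediate
11 | methyl 2-[(3R,6S)-6-(hydroxymethyl)-6-methyl-4-methylidene-1,2-dioxan-3-yl]acetate | C[C@@]1(CO)CC(=C)[C@@H](CC(=O)OC)OO1 | intermediate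
12 | methyl 2-[(3R,6S)-6-({[tert-butyl(dimethyl)silyl]oxy}methyl)-6-methyl-4-methylidene-1,2-dioxan-3-yl]acetate | C[C@@]1(CO[Si](C)(C)C(C)(C)C)CC(=C)[C@@H](CC(=O)OC)OO1 | intermediate
13 | 2-[(3R,6S)-6-({[tert-butyl(dimethyl)silyl]oxy}methyl)-6-methyl-4-methylidene-1,2-dioxan-3-yl]acetic acid | C[C@@]1(CO[Si](C)(C)C(C)(C)C)CC(=C)[C@@H](CC(O)=O)OO1 | intermediate
14 | (3S,4aR,7aR)-3-({[tert-butyl(dimethyl)silyl]oxy}methyl)-4a-(iodomethyl)-3-methyl-3,4,4a,7a-tetrahydrofuro[3,2-c][1,2]dioxin-6(7H)-one, cis-fused | C[C@@]1(CO[Si](C)(C)C(C)(C)C)C[C@@]2(CI)OC(=O)C[C@H]2OO1 | intermediate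
15 | (3S,4aR,7aR)-3-({[tert-butyl(dimethyl)silyl]oxy}methyl)-3,4a-dimethyl-3,4,4a,7a-tetrahydrofuro[3,2-c][1,2]dioxin-6(7H)-one | C[C@@]1(CO[Si](C)(C)C(C)(C)C)C[C@@]2(C)OC(=O)C[C@H]2OO1 | intermediate
16 | (3S,4aR,7aR)-3-(hydroxymethyl)-3,4a-dimethyl-3,4,4a,7a-tetrahydrofuro[3,2-c][1,2]dioxin-6(7H)-one | C[C@@]1(CO)C[C@@]2(C)OC(=O)C[C@H]2OO1 | intermediate
17 | (3S,4aR,7aR)-3,4a-dimethyl-6-oxo-3,4,4a,6,7,7a-hexahydrofuro[3,2-c][1,2]dioxine-3-carbaldehyde | C[C@@]1(C=O)C[C@@]2(C)OC(=O)C[C@H]2OO1 | intermediate
18 | (9-bromononyl)benzene | BrCCCCCCCCCc1ccccc1 | starting material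
19 | triphenyl(9-phenylnonyl)phosphonium bromide | [Br-].c1ccccc1CCCCCCCCC[P+](c1ccccc1)(c1ccccc1)c1ccccc1 | intermediate
20 | triphenyl(9-phenylnonylidene)phosphorane, ylide formed in the flask | c1ccccc1CCCCCCCCC=P(c1ccccc1)(c1ccccc1)c1ccccc1 | intermediate
21 | (3S,4aR,7aR)-3,4a-dimethyl-3-[(1Z)-10-phenyldec-1-en-1-yl]-3,4,4a,7a-tetrahydrofuro[3,2-c][1,2]dioxin-6(7H)-one | C[C@@]1(/C=C\CCCCCCCCc3ccccc3)C[C@@]2(C)OC(=O)C[C@H]2OO1 | intermediate
22 | (3R,4aR,7aR)-3,4a-dimethyl-3-(10-phenyldecyl)-3,4,4a,7a-tetrahydrofuro[3,2-c][1,2]dioxin-6(7H)-one | C[C@@]1(CCCCCCCCCCc2ccccc2)C[C@@]2(C)OC(=O)C[C@H]2OO1 | target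

Total step count: 17. Longest linear sequence: 16 steps (1 to 22 through steps 1–14, 16 and 17); step 15 is a one-step side branch.

Steps most likely to fail

The singlet-oxygen ene reaction (step 7). What may go wrong: hydrogen abstraction from C2 (which would lead to the conjugated tertiary hydroperoxide) or from C5 competes with abstraction from the C4 methyl group, on top of the missing facial control at C3. The fallback makes the C3–O bond by conjugate addition instead of an ene reaction and sets out from alkynol 3. Enyne cross-metathesis with ethene (second-generation Grubbs catalyst, CH2Cl2) should give the diene (2R)-1-[(4-methoxyphenyl)methoxy]-2-methyl-4-methylidenehex-5-en-2-ol F1, and cross-metathesis of its vinyl group with methyl acrylate (second-generation Hoveyda–Grubbs catalyst) the dienoate methyl (2E,6R)-6-hydroxy-7-[(4-methoxyphenyl)methoxy]-6-methyl-4-methylidenehept-2-enoate F2. DDQ then frees the diol methyl (2E,6R)-6,7-dihydroxy-6-methyl-4-methylidenehept-2-enoate F3, selective tosylation (TsCl, Et3N, Bu2SnO) gives the primary tosylate methyl (2E,6R)-6-hydroxy-6-methyl-4-methylidene-7-{[(4-methylphenyl)sulfonyl]oxy}hept-2-enoate F4, and K2CO3 in MeOH closes it to the epoxide methyl (2E)-4-{[(2R)-2-methyloxiran-2-yl]methyl}penta-2,4-dienoate F5. Opening of the epoxide at its tertiary carbon with ethereal H2O2 under H3PMo12O40 catalysis (inversion, as in step 8) gives the hydroxy hydroperoxide methyl (2E,6S)-6-hydroperoxy-7-hydroxy-6-methyl-4-methylidenehept-2-enoate F6. Et2NH in CF3CH2OH then induces 6-exo oxa-Michael addition of the hydroperoxide to C3, and after separation of the C3 epimers the route is rejoined at dioxane 11.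

The iodolactonisation (step 11, key step). What may go wrong: reversible iodonium formation lets the closure drift to the 6-endo mode or lets the silyl ether oxygen take part, or the kinetic cis preference is eroded by equilibration. The fallback keeps the same bond construction but uses a selenium electrophile and radical deselenation, and sets out from acid 13. PhSeCl in CH2Cl2 at −78 °C should close the C4–O bond irreversibly under kinetic control and give the selenide (3S,4aR,7aR)-3-({[tert-butyl(dimethyl)silyl]oxy}methyl)-3-methyl-4a-[(phenylselanyl)methyl]-3,4,4a,7a-tetrahydrofuro[3,2-c][1,2]dioxin-6(7H)-one F7. Bu3SnH with AIBN in toluene at 80 °C cleaves the C–Se bond, and the route is rejoined at 15.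

The Wittig olefination (step 16). What may go wrong: the basic ylide deprotonates the lactone at C2 with β-elimination of the peroxide oxygen, or phosphorus attacks the O–O bond, faster than the ylide adds to the hindered aldehyde. The fallback is a Julia–Kocienski olefination, which uses no phosphorus reagent, and sets out from bromide 18. Alkylation of 1-phenyl-1H-tetrazole-5-thiol (K2CO3, acetone) gives the sulfide 1-phenyl-5-[(9-phenylnonyl)sulfanyl]-1H-tetrazole F8, and oxidation with H2O2 and catalytic (NH4)6Mo7O24 in EtOH gives the sulfone 1-phenyl-5-[(9-phenylnonyl)sulfonyl]-1H-tetrazole F9. Its anion (KN(SiMe3)2, 1,2-dimethoxyethane, −78 °C) is combined with aldehyde 17 to give the E alkene (3S,4aR,7aR)-3,4a-dimethyl-3-[(1E)-10-phenyldec-1-en-1-yl]-3,4,4a,7a-tetrahydrofuro[3,2-c][1,2]dioxin-6(7H)-one F10, and diimide reduction as in step 17 rejoins the route at the target 22.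

Further compounds
F1 | step 7 | (2R)-1-[(4-methoxyphenyl)methoxy]-2-methyl-4-methylidenehex-5-en-2-ol | C[C@](O)(COCc1ccc(OC)cc1)CC(=C)C=C
F2 | step 7 | methyl (2E,6R)-6-hydroxy-7-[(4-methoxyphenyl)methoxy]-6-methyl-4-methylidenehept-2-enoate | COC(=O)/C=C/C(=C)C[C@@](C)(O)COCc1ccc(OC)cc1
F3 | step 7 | methyl (2E,6R)-6,7-dihydroxy-6-methyl-4-methylidenehept-2-enoate | COC(=O)/C=C/C(=C)C[C@@](C)(O)CO
F4 | step 7 | methyl (2E,6R)-6-hydroxy-6-methyl-4-methylidene-7-{[(4-methylphenyl)sulfonyl]oxy}hept-2-enoate | COC(=O)/C=C/C(=C)C[C@@](C)(O)COS(=O)(=O)c1ccc(C)cc1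
F5 | step 7 | methyl (2E)-4-{[(2R)-2-methyloxiran-2-yl]methyl}penta-2,4-dienoate | COC(=O)/C=C/C(=C)C[C@]1(C)CO1
F6 | step 7 | methyl (2E,6S)-6-hydroperoxy-7-hydroxy-6-methyl-4-methylidenehept-2-enoate | COC(=O)/C=C/C(=C)C[C@](C)(OO)CO
F7 | step 11 | (3S,4aR,7aR)-3-({[tert-butyl(dimethyl)silyl]oxy}methyl)-3-methyl-4a-[(phenylselanyl)methyl]-3,4,4a,7a-tetrahydrofuro[3,2-c][1,2]dioxin-6(7H)-one | C[C@@]1(CO[Si](C)(C)C(C)(C)C)C[C@@]2(C[Se]c3ccccc3)OC(=O)C[C@H]2OO1
F8 | step 16 | 1-phenyl-5-[(9-phenylnonyl)sulfanyl]-1H-tetrazole | c1ccccc1CCCCCCCCCSc1nnnn1-c1ccccc1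
F9 | step 16 | 1-phenyl-5-[(9-phenylnonyl)sulfonyl]-1H-tetrazole | O=S(=O)(CCCCCCCCCc1ccccc1)c1nnnn1-c1ccccc1
F10 | step 16 | (3S,4aR,7aR)-3,4a-dimethyl-3-[(1E)-10-phenyldec-1-en-1-yl]-3,4,4a,7a-tetrahydrofuro[3,2-c][1,2]dioxin-6(7H)-one | C[C@@]1(/C=C/CCCCCCCCc3ccccc3)C[C@@]2(C)OC(=O)C[C@H]2OO1
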